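**Plan**

1. Retrosynthesis: the two phenol silyl ethers are removed first. The O–C(=O) unit of the 5-oxo-2,5-dihydrofuran ring is then taken out as CO2 by cutting O1–C2 (ring oxygen to quaternary carbon) and C4–C5 (methoxy-bearing carbon to lactone carbonyl) together. The acyclic C2–C3–C4 unit that remains is cut at aryl–C3 (cross-coupling) and at benzyl CH2–C2 (enolate alkylation), which leads back to methyl 4,4-dimethoxyacetoacetate.
2. Forward order: the prenylated benzyl bromide is joined to the keto ester. A Z enol triflate and a Suzuki–Miyaura coupling fix the tetrasubstituted enoate, and one acetal methoxy group is exchanged for a sulfonyl group. The only ring to be built, the furanone, arises in the key step, and desilylation ends the route.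
3. Enabling feature: ring carbon C4 carries OMe and sits next to the lactone carbonyl, so it is an acyl-anion carbon. Through the ring C3=C4 bond it is also the vinylogous partner of the quaternary C2. A geminal methoxy/sulfonyl pair at C4 makes it first a nucleophile toward CO2, then the origin of an allylic oxocarbenium electrophile whose far end (C2) takes the carboxylate oxygen.
4. Stereochemistry: the single stereocentre, quaternary C2 (R), is created in the key step under control of a chiral quaternary ammonium cation. The racemic centres of earlier intermediates are erased on the way.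

Key step: step 9

Assumption: the sense of induction of the ammonium salt cannot be derived from first principles. The pseudoenantiomer taken (cinchonidinium or cinchoninium series) is the one that favours the (R)-lactone.

Abbreviations: TBS = tert-butyldimethylsilyl, prenyl = 3-methylbut-2-en-1-yl, Tf = trifluoromethanesulfonyl.

**Step 1**
Reactants: 1 4-hydroxybenzaldehyde; 2 prenyl bromide (1-bromo-3-methylbut-2-ene)
Product: 3 4-hydroxy-3-prenylbenzaldehyde
Conditions: KOH, H2O, rt
Reagents that add atoms: none
Why: Phenoxide C-alkylation in water, where hydrogen bonding to the phenoxide oxygen steers the allylic bromide to the free ortho carbon (attack at the primary terminus) while the para position is blocked by the formyl group.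

**Step 2**
Reactants: 3 4-hydroxy-3-prenylbenzaldehyde
Product: 4 4-(TBSO)-3-prenylbenzaldehyde
Conditions: TBSCl, imidazole, DMF, rt
Reagents that add atoms: tert-butyldimethylsilyl chloride, CC(C)(C)[Si](C)(C)Cl
Why: Standard phenol silylation; the aryl silyl ether should survive enolates, zerovalent palladium and mild acid, and it leaves at the end under fluoride without acid that would cyclise the ortho-prenyl phenol.

**Step 3**
Reactants: 4 4-(TBSO)-3-prenylbenzaldehyde
Product: 5 [4-(TBSO)-3-prenylphenyl]methanol
Conditions: NaBH4, MeOH, 0 °C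
Reagents that add atoms: none
Why: Chemoselective borohydride reduction of an aromatic aldehyde that leaves the trisubstituted alkene and the silyl ether untouched.

**Step 4**
Reactants: 5 [4-(TBSO)-3-prenylphenyl]methanol
Product: 6 4-(TBSO)-3-prenylbenzyl bromide
Conditions: CBr4, PPh3, CH2Cl2, 0 °C, used without storage
Reagents that add atoms: carbon tetrabromide, BrC(Br)(Br)Br
Why: Appel reaction, whose neutral conditions convert the benzylic alcohol into the bromide without acid that could add to the prenyl group or strip the silyl ether.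

**Step 5**
Reactants: 6 4-(TBSO)-3-prenylbenzyl bromide; 7 methyl 4,4-dimethoxy-3-oxobutanoate
Product: 8 methyl 2-[4-(TBSO)-3-prenylbenzyl]-4,4-dimethoxy-3-oxobutanoate (racemic)
Conditions: NaH, THF, 0 °C to rt
Reagents that add atoms: none
Why: Acetoacetic ester alkylation of the sodium enolate with a reactive benzylic bromide; the new centre is racemic and is made planar in the next step.

**Step 6**
Reactants: 8 methyl 2-[4-(TBSO)-3-prenylbenzyl]-4,4-dimethoxy-3-oxobutanoate
Product: 9 methyl (Z)-2-[4-(TBSO)-3-prenylbenzyl]-4,4-dimethoxy-3-(triflyloxy)but-2-enoate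
Conditions: NaH, PhNTf2, THF, 0 °C to rt
Reagents that add atoms: N-phenylbis(trifluoromethanesulfonimide), O=S(=O)(N(c1ccccc1)S(=O)(=O)C(F)(F)F)C(F)(F)F
Why: O-sulfonylation of the sodium-chelated enolate, in which enolate oxygen and ester carbonyl are held cis, should give the Z enol triflate (OTf cis to CO2Me).

**Step 7**
Reactants: 9 the Z enol triflate; 10 4-(TBSO)phenylboronic acid
Product: 11 methyl (E)-2-[4-(TBSO)-3-prenylbenzyl]-3-[4-(TBSO)phenyl]-4,4-dimethoxybut-2-enoate
Conditions: Pd(PPh3)4 (5 mol %), K3PO4, THF–H2O, 50 °C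
Reagents that add atoms: none
Why: Suzuki–Miyaura coupling of an electron-poor enol triflate proceeds with retention of alkene geometry, so the aryl group ends cis to the ester and the acetal carbon cis to the benzyl group.

**Step 8**
Reactants: 11 the E acetal enoate
Product: 12 methyl (E)-2-[4-(TBSO)-3-prenylbenzyl]-3-[4-(TBSO)phenyl]-4-methoxy-4-(phenylsulfonyl)but-2-enoate (racemic at C4)
Conditions: PhSO2H, CaCl2, CH2Cl2, 0 °C to rt
Reagents that add atoms: benzenesulfinic acid, OS(=O)c1ccccc1
Why: Exchange of one acetal methoxy group for sulfinate through the oxocarbenium ion is the known route from acetals and lactols to alpha-alkoxy sulfones; sulfur should attack the open acetal carbon and not the fully substituted vinylogous terminus, and the new racemic centre is erased in step 9.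

**Step 9**
Reactants: 12 the alpha-methoxy allyl sulfone; 13 carbon dioxide
Product: 16 methyl (2R)-2-[4-(TBSO)-3-prenylbenzyl]-3-[4-(TBSO)phenyl]-4-methoxy-5-oxo-2,5-dihydrofuran-2-carboxylate, via C4 carbanion 14 (not isolated), via C4 carboxylate 15 (not isolated)
Conditions: CO2 (1 atm), Cs2CO3 (2 equiv), O-allyl-N-(9-anthracenylmethyl)cinchonidinium or -cinchoninium bromide (10 mol %, whichever series gives 16), toluene, 0 °C to rt
Reagents that add atoms: none
Why: Proposed new method: Cs2CO3 removes the C4–H of 12 (alpha to sulfonyl and methoxy, vinylogous to the ester), the ammonium ion pair 14 adds reversibly through C4 to CO2 (new C–C bond), and the now tertiary alpha-methoxy sulfone 15 expels sulfinate while its carboxylate oxygen bonds to the far allyl terminus C2 (new C–O bond), so that CO2 is stitched across the three-carbon unit in a formal [3+2] annulation. The closest known reaction types are carboxylation–cyclisation cascades in which a labile CO2 adduct of a carbon acid is drained by an internal electrophile, annulations in which a sulfonyl group first stabilises the anion and then leaves, the spontaneous sulfinate loss of C-alkylated 2-sulfonyl cyclic ethers, and the closure of a carboxylate on a fully substituted allyl terminus in arylative cyclisations of 2,3-allenoic acids. The furanone closes in a formally 5-endo-trig SN2' mode, acceptable here because methoxy-assisted stretching of the C–S bond turns it into the conrotatory closure of a 1-oxapentadienyl cation whose largest acceptor coefficient lies on C2. The quaternary centre is controlled by the chiral cation: the enantiomers of 15 interconvert by loss and regain of CO2, the anti SN2' geometry ties the C4 configuration and the fixed E alkene to one face of C2, and in toluene, where free charge separation is disfavoured, the ion pair should let one enantiomer close faster (dynamic kinetic resolution, with precedent in cation-directed 5-endo-trig cyclisations under phase transfer). The step needs C4 over C2 carboxylation, secured because only the C4 adduct has an irreversible exit, and it must avoid attack of the ester carbonyl on C4, which the E geometry secures by holding CO2Me away from C4.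

**Step 10**
Reactants: 16 the bis-TBS ether
Product: 17 methyl (2R)-2-[4-hydroxy-3-prenylbenzyl]-3-(4-hydroxyphenyl)-4-methoxy-5-oxo-2,5-dihydrofuran-2-carboxylate
Conditions: TBAF, AcOH, THF, 0 °C
Reagents that add atoms: none
Why: Fluoride cleavage of aryl silyl ethers, buffered with acetic acid so that lactone, methyl ester and the C2 centre are not touched and no strong acid is present that would close the prenyl phenol to a chroman.

**Compound list**

1 | 4-hydroxybenzaldehyde | O=Cc1ccc(O)cc1 | starting material
2 | prenyl bromide | CC(C)=CCBr | starting material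
3 | 4-hydroxy-3-prenylbenzaldehyde | O=Cc1ccc(O)c(CC=C(C)C)c1 | intermediate
4 | 4-(TBSO)-3-prenylbenzaldehyde | O=Cc1ccc(O[Si](C)(C)C(C)(C)C)c(CC=C(C)C)c1 | intermediate
5 | [4-(TBSO)-3-prenylphenyl]methanol | OCc1ccc(O[Si](C)(C)C(C)(C)C)c(CC=C(C)C)c1 | intermediate
6 | 4-(TBSO)-3-prenylbenzyl bromide | BrCc1ccc(O[Si](C)(C)C(C)(C)C)c(CC=C(C)C)c1 | intermediate
7 | methyl 4,4-dimethoxy-3-oxobutanoate | COC(=O)CC(=O)C(OC)OC | starting material
8 | methyl 2-[4-(TBSO)-3-prenylbenzyl]-4,4-dimethoxy-3-oxobutanoate (racemic) | COC(=O)C(Cc1ccc(O[Si](C)(C)C(C)(C)C)c(CC=C(C)C)c1)C(=O)C(OC)OC | intermediate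
9 | methyl (Z)-2-[4-(TBSO)-3-prenylbenzyl]-4,4-dimethoxy-3-(triflyloxy)but-2-enoate | COC(=O)/C(Cc1ccc(O[Si](C)(C)C(C)(C)C)c(CC=C(C)C)c1)=C(\OS(=O)(=O)C(F)(F)F)C(OC)OC | intermediate
10 | 4-(TBSO)phenylboronic acid | OB(O)c1ccc(O[Si](C)(C)C(C)(C)C)cc1 | starting material
11 | methyl (E)-2-[4-(TBSO)-3-prenylbenzyl]-3-[4-(TBSO)phenyl]-4,4-dimethoxybut-2-enoate | COC(=O)/C(Cc1ccc(O[Si](C)(C)C(C)(C)C)c(CC=C(C)C)c1)=C(\c1ccc(O[Si](C)(C)C(C)(C)C)cc1)C(OC)OC | intermediate
12 | methyl (E)-2-[4-(TBSO)-3-prenylbenzyl]-3-[4-(TBSO)phenyl]-4-methoxy-4-(phenylsulfonyl)but-2-enoate (racemic at C4) | COC(=O)/C(Cc1ccc(O[Si](C)(C)C(C)(C)C)c(CC=C(C)C)c1)=C(\c1ccc(O[Si](C)(C)C(C)(C)C)cc1)C(OC)S(=O)(=O)c1ccccc1 | intermediate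
13 | carbon dioxide | O=C=O | starting material
14 | C4 carbanion of 12 (ammonium ion pair, not isolated) | COC(=O)/C(Cc1ccc(O[Si](C)(C)C(C)(C)C)c(CC=C(C)C)c1)=C(\c1ccc(O[Si](C)(C)C(C)(C)C)cc1)[C-](OC)S(=O)(=O)c1ccccc1 | intermediate
15 | C4 carboxylate, 2-methoxy-2-(phenylsulfonyl)but-3-enoate form (both C4 configurations in equilibrium, not isolated) | COC(=O)/C(Cc1ccc(O[Si](C)(C)C(C)(C)C)c(CC=C(C)C)c1)=C(\c1ccc(O[Si](C)(C)C(C)(C)C)cc1)C(OC)(C(=O)[O-])S(=O)(=O)c1ccccc1 | intermediate
16 | methyl (2R)-2-[4-(TBSO)-3-prenylbenzyl]-3-[4-(TBSO)phenyl]-4-methoxy-5-oxo-2,5-dihydrofuran-2-carboxylate | COC(=O)[C@]1(Cc2ccc(O[Si](C)(C)C(C)(C)C)c(CC=C(C)C)c2)OC(=O)C(OC)=C1c1ccc(O[Si](C)(C)C(C)(C)C)cc1 | intermediate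
17 | methyl (2R)-2-[4-hydroxy-3-prenylbenzyl]-3-(4-hydroxyphenyl)-4-methoxy-5-oxo-2,5-dihydrofuran-2-carboxylate | COC(=O)[C@]1(Cc2ccc(O)c(CC=C(C)C)c2)OC(=O)C(OC)=C1c1ccc(O)cc1 | target

**Total step count:** 10. **Longest linear sequence:** 10 steps (1 to 17).

**Steps most likely to fail**

**Step 9.** The CO2 adduct may revert and the anion be reprotonated before sulfinate leaves. If the C–S bond ionises fully before ring closure, facial selectivity at C2 may also be poor. The fallback uses known chemistry only, sets out from 6 and returns at 16.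
- 4'-Hydroxyacetophenone is silylated to 4'-(TBSO)acetophenone F1.
- F1 is C-acylated (NaH, dimethyl carbonate) to methyl 3-[4-(TBSO)phenyl]-3-oxopropanoate F2.
- The sodium enolate of F2 is alkylated with 6 to the racemic alpha-benzyl beta-keto ester F3.
- Enantioselective alpha-hydroxylation of the F3 enolate with an enantiopure (camphorsulfonyl)oxaziridine gives the (R)-alpha-hydroxy beta-keto ester F4.
- Acylation with methoxyacetyl chloride (pyridine, DMAP) gives the methoxyacetate F5.
- Intramolecular aldol condensation of the methoxyacetate enolate onto the aryl ketone (LiHMDS, then dehydration) closes the furanone to 16 without touching C2.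

**Step 8.** The sulfinic acid may strip an aryl silyl ether or add to the prenyl alkene, or sulfinate may be captured at the vinylogous position. The fallback sets out from 11 and returns at 12, and it replaces protic exchange by halide displacement.
- Acetyl chloride with catalytic ZnBr2 in CH2Cl2 converts the acetal into the alpha-chloro ether F6.
- F6 is taken on crude and S-alkylates sodium benzenesulfinate in DMF to give 12.

**Step 1.** O-alkylation and double alkylation may compete with ortho C-alkylation. The fallback sets out from 1 and returns at 3, and it delivers the prenyl group by a sigmatropic shift.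
- O-alkylation of 1 with 3-chloro-3-methylbut-1-yne (CuCl2 catalyst, DBU, MeCN) gives the 1,1-dimethylpropargyl ether F7.
- Semihydrogenation (H2, Pd/CaCO3 poisoned with Pb(OAc)2, quinoline) gives the 1,1-dimethylallyl ether F8.
- Aromatic Claisen rearrangement of F8 in hot N,N-diethylaniline places the linear prenyl group on the ortho carbon.

**Further compounds**

F1 | step 9 | 4'-(TBSO)acetophenone | CC(=O)c1ccc(O[Si](C)(C)C(C)(C)C)cc1
F2 | step 9 | methyl 3-[4-(TBSO)phenyl]-3-oxopropanoate | COC(=O)CC(=O)c1ccc(O[Si](C)(C)C(C)(C)C)cc1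
F3 | step 9 | methyl 2-[4-(TBSO)-3-prenylbenzyl]-3-[4-(TBSO)phenyl]-3-oxopropanoate (racemic) | COC(=O)C(Cc1ccc(O[Si](C)(C)C(C)(C)C)c(CC=C(C)C)c1)C(=O)c1ccc(O[Si](C)(C)C(C)(C)C)cc1
F4 | step 9 | methyl (2R)-2-[4-(TBSO)-3-prenylbenzyl]-2-hydroxy-3-[4-(TBSO)phenyl]-3-oxopropanoate | COC(=O)[C@](C(=O)c1ccc(O[Si](C)(C)C(C)(C)C)cc1)(Cc1ccc(O[Si](C)(C)C(C)(C)C)c(CC=C(C)C)c1)O
F5 | step 9 | methyl (2R)-2-[4-(TBSO)-3-prenylbenzyl]-2-(methoxyacetoxy)-3-[4-(TBSO)phenyl]-3-oxopropanoate | COC(=O)[C@](C(=O)c1ccc(O[Si](C)(C)C(C)(C)C)cc1)(Cc1ccc(O[Si](C)(C)C(C)(C)C)c(CC=C(C)C)c1)OC(=O)COC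
F6 | step 8 | methyl (E)-2-[4-(TBSO)-3-prenylbenzyl]-3-[4-(TBSO)phenyl]-4-chloro-4-methoxybut-2-enoate (racemic at C4) | COC(=O)/C(Cc1ccc(O[Si](C)(C)C(C)(C)C)c(CC=C(C)C)c1)=C(\c1ccc(O[Si](C)(C)C(C)(C)C)cc1)C(Cl)OC
F7 | step 1 | 4-[(2-methylbut-3-yn-2-yl)oxy]benzaldehyde | O=Cc1ccc(OC(C)(C)C#C)cc1
F8 | step 1 | 4-[(2-methylbut-3-en-2-yl)oxy]benzaldehyde | O=Cc1ccc(OC(C)(C)C=C)cc1
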